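**Strategy.** Azulene numbering is used (five-membered ring C1–C3, fusion C3a/C8a, seven-membered ring C4–C8). The cyclopentanol ring is disconnected at C1–C8a and C3–C3a: with C4 as a ketone, C8a is the β- and C3a the α-carbon of an enone, and the tertiary C3 carbinol is an aldol oxygen. The key step therefore joins the zinc homoenolate of 1-isopropylcyclopropanol to the symmetric 3,6-dimethylcyclohepta-2,6-dienone by copper-catalysed asymmetric conjugate addition and in-flask aldol closure, setting the quaternary C8a, the trans ring fusion and C3 while desymmetrising the ring. The surviving enone is then shifted to C6=C7 and turned into the exocyclic allylic alcohol; the vanillate is attached at C4.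

Key step: step 5

Remark: the exact chiral N-heterocyclic carbene (NHC) ligand for step 5 is left open; the enantiomer that directs addition to the Re face of the enone β-carbon is assumed and would be fixed by screening.

**Step 1**
Reactants: 1 2,5-dimethylfuran; 2 1,1,3,3-tetrabromopropan-2-one
Product: 4 (1R,5S)-1,5-dimethyl-8-oxabicyclo[3.2.1]oct-6-en-3-one, via cis-2,4-dibromo cycloadduct 3 (not isolated)
Conditions: Zn–Cu couple, THF, −10 → 22 °C; then Zn–Cu couple, NH4Cl, MeOH, 22 °C
Reagents that add atoms: none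
Why: Zinc reduction of 2 should give a dibromo-oxyallyl cation that undergoes (4+3) cycloaddition across C2/C5 of the electron-rich furan, the bridged geometry allowing only the meso adduct 3, whose two α-bromines are then removed by zinc reduction of the α-bromoketone.

**Step 2**
Reactants: 4 (1R,5S)-1,5-dimethyl-8-oxabicyclo[3.2.1]oct-6-en-3-one
Product: 5 (1R,5S)-1,5-dimethyl-8-oxabicyclo[3.2.1]octan-3-one
Conditions: H2 (1 atm), Pd/C, EtOAc, 22 °C
Reagents that add atoms: none
Why: Heterogeneous catalytic hydrogenation should saturate the strained disubstituted C6=C7 alkene without touching the ketone or the bridging ether, and creates no stereocentre (5 is meso).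

**Step 3**
Reactants: 5 (1R,5S)-1,5-dimethyl-8-oxabicyclo[3.2.1]octan-3-one
Product: 7 3,6-dimethylcyclohepta-2,6-dien-1-one, via hydroxy enone 6 (not isolated)
Conditions: TsOH·H2O (10 mol%), toluene, reflux, Dean–Stark trap
Reagents that add atoms: none
Why: Twofold acid-catalysed β-elimination, in which retro-oxa-Michael opening of the β-alkoxy ketone gives 6 and its tertiary β-hydroxy ketone then dehydrates, should be driven by azeotropic water removal and by formation of two trisubstituted conjugated alkenes; all stereocentres are destroyed.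

**Step 4**
Reactants: 8 methyl 2-methylpropanoate
Product: 9 1-(propan-2-yl)cyclopropan-1-ol
Conditions: EtMgBr (2.4 equiv), Ti(OiPr)4 (15 mol%), Et2O, 0 → 22 °C
Reagents that add atoms: ethylmagnesium bromide, CC[Mg]Br
Why: Kulinkovich reaction, in which the titanacyclopropane formed from EtMgBr and Ti(OiPr)4 acts as a 1,2-dicarbanion toward the ester and gives the 1-substituted cyclopropanol (no stereocentre).

**Step 5**
Reactants: 7 3,6-dimethylcyclohepta-2,6-dien-1-one; 9 1-(propan-2-yl)cyclopropan-1-ol
Product: 12 (3R,3aR,8aS)-3-hydroxy-6,8a-dimethyl-3-(propan-2-yl)-2,3,3a,7,8,8a-hexahydroazulen-4(1H)-one, via zinc homoenolate 10 (not isolated), via zinc dienolate 11 (not isolated)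
Conditions: 9 (2.0 equiv), Et2Zn (1.0 equiv), toluene, 0 → 22 °C; then 7 (1.3 equiv), Cu(OTf)2 (5 mol%), chiral imidazolinium salt (NHC precursor, 6 mol%), Et2O, −20 → 22 °C, 12 h; aq. NH4Cl
Reagents that add atoms: none
Why: Proposed new method: Et2Zn deprotonates 9, whose zinc alkoxide ring-opens by β-carbon elimination to the homoenolate 10; transmetalation to the chiral NHC–copper catalyst (monovalent copper, formed in the flask from Cu(OTf)2) and 1,4-addition to the Re face of C3 of 7 (C6 is equivalent by the twofold axis) forms C1–C8a and gives the zinc dienolate 11, whose α-carbon (C3a) then adds to the pendant isopropyl ketone to form C3–C3a. The closest known reaction types are the enantioselective conjugate addition of cyclopropanol-derived zinc homoenolates to acyclic enones with ensuing aldol closure, and the copper–NHC-catalysed addition of organozinc reagents to β-methyl cycloalkenones that creates quaternary centres; their merger on a β,β-disubstituted cyclic dienone is untested. The cyclopentane closes by a 5-(enolexo)-exo-trig aldol addition, the seven-membered ring being already in place. C8a is set by the catalyst (the two enone termini are homotopic, so facial choice alone decides the enantiomer), whereas C3a and C3 are expected to settle under thermodynamic control through the reversible zinc aldolate, the trans-fused isomer with a C3–O/C4=O zinc chelate being the one that places the isopropyl group anti to both C4 and the angular methyl. The step needs 1,4- over 1,2-addition (copper), α-reactivity of the cross-conjugated dienolate (favoured by the five-membered closure) and mono-annulation, the last secured by the excess of 7 and by the dienolate character of 11, which deactivates the second enone until the aldol has occurred.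

**Step 6**
Reactants: 12 (3R,3aR,8aS)-3-hydroxy-6,8a-dimethyl-3-(propan-2-yl)-2,3,3a,7,8,8a-hexahydroazulen-4(1H)-one
Product: 14 (3R,3aR,8aR)-3-hydroxy-6,8a-dimethyl-3-(propan-2-yl)-2,3,3a,5,8,8a-hexahydroazulen-4(1H)-one, via potassium dienolate 13 (not isolated)
Conditions: KOtBu (2.5 equiv), t-BuOH–THF, 22 °C; then inverse quench into AcOH–H2O, 0 °C
Reagents that add atoms: none
Why: Deconjugative isomerisation, in which γ-deprotonation at C7 gives the thermodynamic linear dienolate 13 and kinetic protonation at the α-carbon C5 should give the β,γ-unsaturated ketone; C3a and C3 stay under the same thermodynamic (retro-aldol/epimerisation) control as in step 5.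

**Step 7**
Reactants: 14 (3R,3aR,8aR)-3-hydroxy-6,8a-dimethyl-3-(propan-2-yl)-2,3,3a,5,8,8a-hexahydroazulen-4(1H)-one
Product: 15 (3R,3aS,4S,8aR)-6,8a-dimethyl-3-(propan-2-yl)-1,2,3,3a,4,5,8,8a-octahydroazulene-3,4-diol
Conditions: Me4NBH(OAc)3 (5 equiv), MeCN–AcOH (1:1), −25 °C
Reagents that add atoms: none
Why: Evans–Saksena reduction, in which the C3 hydroxyl exchanges onto boron and should deliver hydride to the β face of the C4 carbonyl (the face on which the C3 oxygen lies in the trans-fused skeleton), giving the anti-1,3-diol with the equatorial 4α-hydroxyl, (4S).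

**Step 8**
Reactants: 15 (3R,3aS,4S,8aR)-6,8a-dimethyl-3-(propan-2-yl)-1,2,3,3a,4,5,8,8a-octahydroazulene-3,4-diol
Product: 16 (3R,3aS,4S,6R,7S,8aR)-6,7-epoxy-6,8a-dimethyl-3-(propan-2-yl)decahydroazulene-3,4-diol
Conditions: VO(acac)2 (5 mol%), t-BuOOH (1.5 equiv), CH2Cl2, 0 → 22 °C
Reagents that add atoms: tert-butyl hydroperoxide, CC(C)(C)OO
Why: Hydroxyl-directed epoxidation, in which the vanadate ester of the homoallylic 4α-hydroxyl should deliver oxygen to the α face of the C6=C7 alkene, the face that is also anti to the angular C8a methyl, setting (6R,7S).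

**Step 9**
Reactants: 16 (3R,3aS,4S,6R,7S,8aR)-6,7-epoxy-6,8a-dimethyl-3-(propan-2-yl)decahydroazulene-3,4-diol; 17 4-acetoxy-3-methoxybenzoic acid
Product: 18 (3R,3aS,4S,6R,7S,8aR)-6,7-epoxy-3-hydroxy-6,8a-dimethyl-3-(propan-2-yl)decahydroazulen-4-yl 4-acetoxy-3-methoxybenzoate
Conditions: DCC (1.5 equiv), DMAP (0.2 equiv), CH2Cl2, 22 °C
Reagents that add atoms: none
Why: Steglich esterification should acylate the only secondary hydroxyl (C4), since the tertiary C3 hydroxyl and the epoxide are inert under these neutral conditions; no stereocentre is touched.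

**Step 10**
Reactants: 18 (3R,3aS,4S,6R,7S,8aR)-6,7-epoxy-3-hydroxy-6,8a-dimethyl-3-(propan-2-yl)decahydroazulen-4-yl 4-acetoxy-3-methoxybenzoate
Product: 19 (3R,3aS,4S,7S,8aR)-3,7-dihydroxy-8a-methyl-6-methylidene-3-(propan-2-yl)decahydroazulen-4-yl 4-acetoxy-3-methoxybenzoate
Conditions: Cp2TiCl2 (2.5 equiv), Mn dust, THF, 22 °C; then H2O
Reagents that add atoms: none
Why: Epoxide-to-allylic-alcohol isomerisation by Cp2TiCl (trivalent titanium, formed in the flask), in which homolytic opening gives the tertiary C6 radical with the C7–O bond intact and hydrogen loss from the least hindered β-position, the C6 methyl group, should give the exocyclic alkene, so (7S) follows from the epoxide.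

**Step 11**
Reactants: 19 (3R,3aS,4S,7S,8aR)-3,7-dihydroxy-8a-methyl-6-methylidene-3-(propan-2-yl)decahydroazulen-4-yl 4-acetoxy-3-methoxybenzoate
Product: 20 (3R,3aS,4S,7S,8aR)-3,7-dihydroxy-8a-methyl-6-methylidene-3-(propan-2-yl)decahydroazulen-4-yl 4-hydroxy-3-methoxybenzoate
Conditions: pyrrolidine (5 equiv), CH2Cl2, 0 °C
Reagents that add atoms: none
Why: Aminolysis of the phenolic acetate, an activated aryl ester, should be much faster than attack on the hindered secondary benzoate and releases the phenol without touching other groups.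

**Compound list**
1 | 2,5-dimethylfuran | Cc1ccc(C)o1 | starting material
2 | 1,1,3,3-tetrabromopropan-2-one | O=C(C(Br)Br)C(Br)Br | starting material
3 | (1R,2S,4R,5S)-2,4-dibromo-1,5-dimethyl-8-oxabicyclo[3.2.1]oct-6-en-3-one (meso, both bromines equatorial) | C[C@@]12C=C[C@@](C)(O1)[C@H](Br)C(=O)[C@@H]2Br | intermediate
4 | (1R,5S)-1,5-dimethyl-8-oxabicyclo[3.2.1]oct-6-en-3-one (meso) | C[C@@]12C=C[C@@](C)(O1)CC(=O)C2 | intermediate
5 | (1R,5S)-1,5-dimethyl-8-oxabicyclo[3.2.1]octan-3-one (meso) | C[C@@]12CC[C@@](C)(O1)CC(=O)C2 | intermediate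
6 | 6-hydroxy-3,6-dimethylcyclohept-2-en-1-one (racemic) | CC1=CC(=O)CC(C)(O)CC1 | intermediate
7 | 3,6-dimethylcyclohepta-2,6-dien-1-one | CC1=CC(=O)C=C(C)CC1 | intermediate
8 | methyl 2-methylpropanoate | COC(=O)C(C)C | starting material
9 | 1-(propan-2-yl)cyclopropan-1-ol | CC(C)C1(O)CC1 | intermediate
10 | bis(4-methyl-3-oxopentyl)zinc (zinc homoenolate) | CC(C)C(=O)CC[Zn]CCC(=O)C(C)C | intermediate
11 | (4-methyl-3-oxopentyl)zinc enolate of (6S)-3,6-dimethyl-6-(4-methyl-3-oxopentyl)cyclohept-2-en-1-one (O–C1=C7 dienolate) | CC1=CC(O[Zn]CCC(=O)C(C)C)=C[C@](C)(CCC(=O)C(C)C)CC1 | intermediate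
12 | (3R,3aR,8aS)-3-hydroxy-6,8a-dimethyl-3-(propan-2-yl)-2,3,3a,7,8,8a-hexahydroazulen-4(1H)-one | CC1=CC(=O)[C@@H]2[C@](C)(CC[C@@]2(O)C(C)C)CC1 | intermediate
13 | potassium C4-dienolate of 12 (C4=C5 and C6=C7, stereocentres as in 12) | CC1=CC[C@@]2(C)CC[C@@](O)(C(C)C)[C@@H]2C([O-])=C1.[K+] | intermediate
14 | (3R,3aR,8aR)-3-hydroxy-6,8a-dimethyl-3-(propan-2-yl)-2,3,3a,5,8,8a-hexahydroazulen-4(1H)-one | CC1=CC[C@@]2(C)CC[C@@](O)(C(C)C)[C@@H]2C(=O)C1 | intermediate
15 | (3R,3aS,4S,8aR)-6,8a-dimethyl-3-(propan-2-yl)-1,2,3,3a,4,5,8,8a-octahydroazulene-3,4-diol | CC1=CC[C@@]2(C)CC[C@@](O)(C(C)C)[C@@H]2[C@@H](O)C1 | intermediate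
16 | (3R,3aS,4S,6R,7S,8aR)-6,7-epoxy-6,8a-dimethyl-3-(propan-2-yl)decahydroazulene-3,4-diol | C[C@]12O[C@H]1C[C@@]3(C)CC[C@@](O)(C(C)C)[C@@H]3[C@@H](O)C2 | intermediate
17 | 4-acetoxy-3-methoxybenzoic acid | COc1cc(C(=O)O)ccc1OC(C)=O | starting material
18 | (3R,3aS,4S,6R,7S,8aR)-6,7-epoxy-3-hydroxy-6,8a-dimethyl-3-(propan-2-yl)decahydroazulen-4-yl 4-acetoxy-3-methoxybenzoate | C[C@]12O[C@H]1C[C@@]3(C)CC[C@@](O)(C(C)C)[C@@H]3[C@@H](OC(=O)c4ccc(OC(C)=O)c(OC)c4)C2 | intermediate
19 | (3R,3aS,4S,7S,8aR)-3,7-dihydroxy-8a-methyl-6-methylidene-3-(propan-2-yl)decahydroazulen-4-yl 4-acetoxy-3-methoxybenzoate | C=C1C[C@H](OC(=O)c2ccc(OC(C)=O)c(OC)c2)[C@@H]2[C@](C)(CC[C@@]2(O)C(C)C)C[C@@H]1O | intermediate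
20 | (3R,3aS,4S,7S,8aR)-3,7-dihydroxy-8a-methyl-6-methylidene-3-(propan-2-yl)decahydroazulen-4-yl 4-hydroxy-3-methoxybenzoate | C=C1C[C@H](OC(=O)c2ccc(O)c(OC)c2)[C@@H]2[C@](C)(CC[C@@]2(O)C(C)C)C[C@@H]1O | target

**Step count and risks**
Total step count: 11. Longest linear sequence: 10 (steps 1–3 and 5–11; step 4 is a one-step side branch).

Steps most likely to fail:

1. Step 5 (Proposed new method). The chelated homoenolate may transfer too slowly to copper and to a β,β-disubstituted enone, an uncatalysed zinc pathway may erode enantioface control, and a second annulation may occur at the remaining enone. Fallback with known chemistry, setting out from 9 and 7 and returning at 12: ring-opening bromination of 9 with NBS gives 1-bromo-4-methylpentan-3-one F1, which is ketalised with ethylene glycol (TsOH) to 2-(2-bromoethyl)-2-(propan-2-yl)-1,3-dioxolane F2. Its Grignard reagent, [2-(2-isopropyl-1,3-dioxolan-2-yl)ethyl]magnesium bromide F3, is added to 7 under Cu(OTf)2/chiral imidazolinium (NHC) catalysis, the established copper-catalysed asymmetric conjugate addition of Grignard reagents to β-methyl cycloalkenones, to give the ketal enone F4. Aqueous HCl then frees the 1,6-diketone F5, and KOtBu in t-BuOH closes the aldol under thermodynamic control to 12.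

2. Step 6. Protonation may occur at the γ-carbon and return the conjugated enone, the exocyclic dienolate may form, and the alkoxide may open by retro-aldol without re-closing cleanly. Fallback, setting out from 12 and returning at 14: TMSOTf/Et3N converts 12 into the 3,4-bis(trimethylsilyl) dienol ether F6, which is isolated free of base. Buffered fluoride (TBAF, AcOH, THF, −78 °C) then protonates C5 and cleaves the tertiary silyl ether to give 14.

3. Step 10. Hydrogen may be lost toward C5 instead of the methyl group (endocyclic alkene), and reductive deoxygenation of the epoxide may compete. Fallback, setting out from 15 and returning at 19: 15 is esterified with 17 (DCC, DMAP) to the alkene ester F7. A Schenck ene reaction with singlet oxygen (O2, tetraphenylporphyrin, hν, CH2Cl2), which should attack the α face anti to the angular methyl, gives the allylic hydroperoxide F8, reduced in the flask with PPh3 to 19.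

**Further compounds**
F1 | step 5 | 1-bromo-4-methylpentan-3-one | CC(C)C(=O)CCBr
F2 | step 5 | 2-(2-bromoethyl)-2-(propan-2-yl)-1,3-dioxolane | CC(C)C1(CCBr)OCCO1
F3 | step 5 | [2-(2-isopropyl-1,3-dioxolan-2-yl)ethyl]magnesium bromide | CC(C)C1(CC[Mg]Br)OCCO1
F4 | step 5 | (6S)-3,6-dimethyl-6-{2-[2-(propan-2-yl)-1,3-dioxolan-2-yl]ethyl}cyclohept-2-en-1-one | CC1=CC(=O)C[C@](C)(CCC2(C(C)C)OCCO2)CC1
F5 | step 5 | (6S)-3,6-dimethyl-6-(4-methyl-3-oxopentyl)cyclohept-2-en-1-one | CC1=CC(=O)C[C@](C)(CCC(=O)C(C)C)CC1
F6 | step 6 | 3,4-bis(trimethylsilyl) dienol ether of 12 (C4=C5 and C6=C7, stereocentres as in 12) | CC1=CC[C@@]2(C)CC[C@@](O[Si](C)(C)C)(C(C)C)[C@@H]2C(O[Si](C)(C)C)=C1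
F7 | step 10 | (3R,3aS,4S,8aR)-3-hydroxy-6,8a-dimethyl-3-(propan-2-yl)-1,2,3,3a,4,5,8,8a-octahydroazulen-4-yl 4-acetoxy-3-methoxybenzoate | CC1=CC[C@@]2(C)CC[C@@](O)(C(C)C)[C@@H]2[C@@H](OC(=O)c3ccc(OC(C)=O)c(OC)c3)C1
F8 | step 10 | (3R,3aS,4S,7S,8aR)-7-hydroperoxy-3-hydroxy-8a-methyl-6-methylidene-3-(propan-2-yl)decahydroazulen-4-yl 4-acetoxy-3-methoxybenzoate | C=C1C[C@H](OC(=O)c2ccc(OC(C)=O)c(OC)c2)[C@@H]2[C@](C)(CC[C@@]2(O)C(C)C)C[C@@H]1OO
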